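The runs were computed with made-up constants, noise included.

| flask | substrate | gas phase | remark | time |
|---|---|---|---|---|
| blue | 23 mM | 4.8 mM (held) | run made earlier |  |
| green | 52 mM | 4.8 mM (held) | run made earlier |  |
| flask | 35 mM | 4.8 mM (held) |  | 50 min |

| run | time / min | target / % |
|---|---|---|
| blue | 3.00 | 1.1 |
| blue | 8.00 | 5.9 |
| blue | 15.0 | 12.3 |
| blue | 40.0 | 31.9 |
| green | 3.00 | 1.8 |
| green | 8.00 | 6.6 |
| green | 15.0 | 13.1 |
| green | 40.0 | 26.0 |

(standard deviation of a reading: 1 percentage point)

- in percentages every species weighs as the substrate in it: one homo dimer counts as two
- at the start none of the gas is dissolved
- steps that have been proposed: gas phase <-> dissolved gas; 2 substrate -> homo dimer; substrate -> side product; substrate + dissolved gas -> target; target <-> isomer of the product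

- west: doubling the transfer coefficient of the gas phase, all else as stated
- south: doubling the saturation concentration of gas phase, all else as stated

1. how much target there is at 50 min, in percent of the substrate charged
2. the change that raises the amount of target at 50 min, in percent of the substrate charged most ("none" if none brings more than 2 percentage points) (west / south / none)
3. amount of target at 50 min, in percent of the substrate charged, after west

The pitfall is to carry the percentages of the blue run straight over to a flask of another charge, for that is the symmetric case, the zero of the scale, in which every step that uses substrate goes first order in it at a fixed [dissolved gas] and the percent curve ignores the charge. The departure from that zero is measured by the charge exponent, 0.251, the power of the charge by which percent target falls, an apparent excess order, read from blue and green at 40.0 min. Folding in the 35 mM of the flask, the reckoning here gives 28.7 % at that time. One number is not enough, though: at 15.0 min the same exponent reads −0.0772, and a scatter of 1 percentage point on a reading moves it by 0.0997, more than its distance from zero. Up to 50 min the reckoning adds the scaled last slope of blue at half its value, because the slope of green has already sunk to about half, and commits to 32.2 %.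

The forecast stands higher, at 34.5 %, with 36.5 % after west and south as the best change: “Doubling saturation nearly doubles the rate, so south wins clearly.”

    gas phase ⇌ dissolved gas, rate k1*(csat - [dissolved gas]) (kL = 0.330 min⁻¹)
    2 substrate → homo dimer (k = 0.0610 L mol⁻¹ min⁻¹)
    substrate → side product (k = 0.00550 min⁻¹)
    substrate + dissolved gas → target (k = 4.10 L mol⁻¹ min⁻¹)
    target ⇌ isomer of the product (K = 0.580, k = 0.0160 min⁻¹)

The flask gives 32.9 %, south as the best change with 17 points against 3.2 points for west, and 36.1 % after west, so the forecast holds within its margin; it would be wrong if a run put target outside that margin, and 65.0 mM is the nearest charge above this one at which the amount of target has moved by 5 points. At 16.5 min the flask makes target 5.23 times faster than it uses it up, each step taken net, and at 50.0 min its 32.9 % of target stands beside 31.7 % of substrate. Carried from the flask to the neighbour at 60 mM, the exponent gives 28.7 % against the simulated 28.6 %, and that neighbour holds 14.6 % of homo dimer against 8.69 % in the flask.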